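**Retrosynthetic overview**
- Target 16 comes from 4-bromo-3-butyl-5-methylenefuranone 12 by two rounds of Br2 addition and HBr elimination on the exocyclic alkene.
- 12 comes from 4-bromo-3-butyl-5-methylbutenolide 10 (C5 bromination, then HBr loss), and 10 from 3-butyl-5-methyltetronic acid 9 by deoxybromination.
- 9 contains the only ring; it is formed early by desilylative lactonisation of the γ-silyloxy β-keto ester 6 and kept to the end.
- 6 comes from an intermolecular crossed Claisen condensation that makes the C3–C4 bond: the lithium enolate of ethyl hexanoate (C2, C3 and butyl) adds to O-TBS ethyl lactate (C4, C5 and the future exocyclic carbon).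

Assumption: the target has no stereocentre and its exocyclic alkene carries two identical bromines, so it is achiral with no E/Z isomer; racemic ethyl lactate is used and intermediate stereocentres are left uncontrolled because all are erased.

**Step 1**
Reactants: 1 ethyl 2-hydroxypropanoate (racemic ethyl lactate)
Product: 2 ethyl 2-((tert-butyldimethylsilyl)oxy)propanoate (racemic)
Conditions: TBSCl (1.1 equiv), imidazole (2.2 equiv), DMF, 0 °C to rt
Reagents that add atoms: tert-butyldimethylsilyl chloride, CC(C)(C)[Si](C)(C)Cl
Why: Standard silyl ether protection of a secondary alcohol, which masks the hydroxyl so the ester can act as a clean acyl acceptor.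

**Step 2**
Reactants: 3 ethyl hexanoate (2.2 equiv); 2 ethyl 2-((tert-butyldimethylsilyl)oxy)propanoate
Product: 6 ethyl 2-butyl-4-((tert-butyldimethylsilyl)oxy)-3-oxopentanoate (diastereomer mixture), via lithium enolate of ethyl hexanoate 4 (not isolated), via lithium enolate of keto ester 5 (not isolated)
Conditions: LiN(i-Pr)2 (commercial solution, 2.2 equiv), THF, −78 °C, 45 min; add 2, −78 to −20 °C; AcOH quench at −78 °C
Reagents that add atoms: none
Why: Crossed Claisen condensation in which the preformed ester enolate acylates the more electrophilic α-silyloxy ester, and the second equivalent of enolate deprotonates the β-keto ester to drive the reaction and shield the ketone; both stereocentres are uncontrolled and erased later.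

**Step 3**
Reactants: 6 ethyl 2-butyl-4-((tert-butyldimethylsilyl)oxy)-3-oxopentanoate
Product: 9 3-butyl-4-hydroxy-5-methylfuran-2(5H)-one (3-butyl-5-methyltetronic acid; racemic), via ethyl 2-butyl-4-hydroxy-3-oxopentanoate 7 (not isolated), via tetrabutylammonium tetronate salt 8 (not isolated)
Conditions: Bu4NF (1.0 M in THF, 2.0 equiv), THF, 0 °C to rt; then 1 M HCl to pH 1, EtOAc extraction
Reagents that add atoms: none
Why: Fluoride desilylation frees the γ-oxygen, which lactonises onto the ester by a five-membered-ring transesterification to give the stable tetronate; the C2 stereocentre becomes sp2.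

**Step 4**
Reactants: 9 3-butyl-4-hydroxy-5-methylfuran-2(5H)-one
Product: 10 4-bromo-3-butyl-5-methylfuran-2(5H)-one (racemic)
Conditions: (COBr)2 (1.3 equiv), DMF (1.5 equiv), CH2Cl2, 0 °C to rt; NaHCO3 work-up
Reagents that add atoms: oxalyl bromide, BrC(=O)C(=O)Br
Why: Vilsmeier-type deoxybromination in which the enol oxygen of the vinylogous acid is activated as an iminium ether and displaced by bromide through addition–elimination, placing bromine only at C4.

**Step 5**
Reactants: 10 4-bromo-3-butyl-5-methylfuran-2(5H)-one
Product: 11 4,5-dibromo-3-butyl-5-methylfuran-2(5H)-one (racemic; crude, used directly)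
Conditions: NBS (1.05 equiv), AIBN (5 mol %), PhCF3, 85 °C; cool, filter, concentrate
Reagents that add atoms: N-bromosuccinimide, O=C1CCC(=O)N1Br
Why: Wohl–Ziegler radical bromination at the C5–H, which is tertiary, allylic and next to oxygen and so the weakest C–H bond, with bromine capture at C5 keeping the butenolide conjugated.

**Step 6**
Reactants: 11 4,5-dibromo-3-butyl-5-methylfuran-2(5H)-one
Product: 12 4-bromo-3-butyl-5-methylenefuran-2(5H)-one (kept cold and dilute, used promptly)
Conditions: Et3N (1.5 equiv), CH2Cl2, 0 °C to rt, 1 h
Reagents that add atoms: none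
Why: Dehydrobromination of the tertiary α-oxy allylic bromide, where the methyl group is the only source of a β-hydrogen, gives the exocyclic enol-lactone alkene and removes the last stereocentre.

**Step 7**
Reactants: 12 4-bromo-3-butyl-5-methylenefuran-2(5H)-one
Product: 14 (Z)-4-bromo-5-(bromomethylene)-3-butylfuran-2(5H)-one (mainly Z; the E/Z ratio does not matter), via 4,5-dibromo-5-(bromomethyl)-3-butylfuranone 13 (not isolated)
Conditions: Br2 (1.05 equiv), CH2Cl2, 0 °C, dark; then DBU (1.1 equiv), −20 to 0 °C
Reagents that add atoms: bromine, BrBr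
Why: Electrophilic bromine addition occurs at the electron-rich exocyclic enol-ether alkene and not the electron-poor ring alkene, and E2 dehydrobromination of the tertiary bromide then restores the exocyclic alkene with one bromine on it.

**Step 8**
Reactants: 14 (Z)-4-bromo-5-(bromomethylene)-3-butylfuran-2(5H)-one
Product: 16 4-bromo-3-butyl-5-(dibromomethylene)furan-2(5H)-one, via 4,5-dibromo-3-butyl-5-(dibromomethyl)furanone 15 (not isolated)
Conditions: Br2 (1.2 equiv), CH2Cl2, rt, ambient light; then DBU (1.1 equiv), 0 °C
Reagents that add atoms: bromine, BrBr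
Why: A second bromine addition and dehydrobromination on the same alkene, where the CHBr2 hydrogen is the only β-hydrogen, gives the symmetric dibromomethylene group with no stereochemical issue.

**Compound list**
1 | ethyl 2-hydroxypropanoate (racemic ethyl lactate) | CC(O)C(=O)OCC | starting material
2 | ethyl 2-((tert-butyldimethylsilyl)oxy)propanoate (racemic) | CC(O[Si](C)(C)C(C)(C)C)C(=O)OCC | intermediate
3 | ethyl hexanoate | CCCCCC(=O)OCC | starting material
4 | lithium enolate of ethyl hexanoate (lithium 1-ethoxyhex-1-en-1-olate) | [Li+].CCCCC=C([O-])OCC | intermediate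
5 | lithium enolate of ethyl 2-butyl-4-((tert-butyldimethylsilyl)oxy)-3-oxopentanoate | [Li+].CCCCC(C(=O)OCC)=C([O-])C(C)O[Si](C)(C)C(C)(C)C | intermediate
6 | ethyl 2-butyl-4-((tert-butyldimethylsilyl)oxy)-3-oxopentanoate (diastereomer mixture, racemic) | CCCCC(C(=O)OCC)C(=O)C(C)O[Si](C)(C)C(C)(C)C | intermediate
7 | ethyl 2-butyl-4-hydroxy-3-oxopentanoate | CCCCC(C(=O)OCC)C(=O)C(C)O | intermediate
8 | tetrabutylammonium 3-butyl-5-methyl-2-oxo-2,5-dihydrofuran-4-olate | CCCC[N+](CCCC)(CCCC)CCCC.CCCCC1=C([O-])C(C)OC1=O | intermediate
9 | 3-butyl-4-hydroxy-5-methylfuran-2(5H)-one (racemic) | CCCCC1=C(O)C(C)OC1=O | intermediate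
10 | 4-bromo-3-butyl-5-methylfuran-2(5H)-one (racemic) | CCCCC1=C(Br)C(C)OC1=O | intermediate
11 | 4,5-dibromo-3-butyl-5-methylfuran-2(5H)-one (racemic) | CCCCC1=C(Br)C(C)(Br)OC1=O | intermediate
12 | 4-bromo-3-butyl-5-methylenefuran-2(5H)-one | CCCCC1=C(Br)C(=C)OC1=O | intermediate
13 | 4,5-dibromo-5-(bromomethyl)-3-butylfuran-2(5H)-one (racemic) | CCCCC1=C(Br)C(Br)(CBr)OC1=O | intermediate
14 | (Z)-4-bromo-5-(bromomethylene)-3-butylfuran-2(5H)-one | CCCCC1=C(Br)/C(=C/Br)OC1=O | intermediate
15 | 4,5-dibromo-3-butyl-5-(dibromomethyl)furan-2(5H)-one (racemic) | CCCCC1=C(Br)C(Br)(C(Br)Br)OC1=O | intermediate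
16 | 4-bromo-3-butyl-5-(dibromomethylene)furan-2(5H)-one | CCCCC1=C(Br)C(=C(Br)Br)OC1=O | target

**Totals**
Total step count: 8. Longest linear sequence: 8 steps (1 to 16); ethyl hexanoate 3 enters at step 2.

**Three steps most likely to fail, with fallbacks**

Step 2 (crossed Claisen). The risk is proton transfer to the enolate from the α-hydrogen of 2, or self-condensation of ethyl hexanoate on warming. The fallback sets out from 2 and reaches the same carbon–carbon bond by aldol addition and oxidation. Ester 2 is reduced with i-Bu2AlH (1.05 equiv, CH2Cl2, −78 °C) to 2-((tert-butyldimethylsilyl)oxy)propanal F1. The enolate 4 (from 3 and LiN(i-Pr)2, THF, −78 °C) adds to this aldehyde to give ethyl 2-butyl-3-hydroxy-4-((tert-butyldimethylsilyl)oxy)pentanoate F2 as a diastereomer mixture. Dess–Martin periodinane (CH2Cl2, NaHCO3, rt) oxidises the secondary alcohol, and the route is rejoined at 6.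

Step 5 (radical bromination). The risk is competing bromination at the allylic CH2 of the butyl chain or over-bromination. The fallback sets out from 10 and uses ionic bromination in place of the radical one. Compound 10 is converted with TIPSOTf and Et3N (CH2Cl2, 0 °C) into ((4-bromo-3-butyl-5-methylfuran-2-yl)oxy)triisopropylsilane F3. This silyloxyfuran is brominated at its γ-carbon with NBS (THF, −78 °C), where only C5 can give the conjugated butenolide, and the route is rejoined at 11.

Step 8 (second bromination and elimination). The risk is sluggish addition of Br2 to the deactivated bromoalkene, or attack of the amine base on the bromofuranone. The fallback sets out from 14 and replaces dibromide formation and base elimination by bromohydrin formation and acid dehydration. Treating 14 with NBS in acetone–water (0 °C to rt) gives the lactol 4-bromo-3-butyl-5-(dibromomethyl)-5-hydroxyfuran-2(5H)-one F4. Dehydration with P4O10 in toluene at 80 °C then gives the target, so the route is rejoined at 16.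

**Further compounds**
F1 | step 2 | 2-((tert-butyldimethylsilyl)oxy)propanal | CC(O[Si](C)(C)C(C)(C)C)C=O
F2 | step 2 | ethyl 2-butyl-3-hydroxy-4-((tert-butyldimethylsilyl)oxy)pentanoate | CCCCC(C(=O)OCC)C(O)C(C)O[Si](C)(C)C(C)(C)C
F3 | step 5 | ((4-bromo-3-butyl-5-methylfuran-2-yl)oxy)triisopropylsilane | CCCCc1c(Br)c(C)oc1O[Si](C(C)C)(C(C)C)C(C)C
F4 | step 8 | 4-bromo-3-butyl-5-(dibromomethyl)-5-hydroxyfuran-2(5H)-one | CCCCC1=C(Br)C(O)(C(Br)Br)OC1=O
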